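The dodecanoyl ketone is disconnected between its carbonyl carbon and the adjacent chain methylene, so that the whole alkyl chain arrives as 1-undecene and the rest of the molecule as an aryl aldehyde. The key step is a phenol-directed, rhodium-catalysed linear hydroacylation: the formyl C–H of fully unprotected 3-flavanyl-2,4,6-trihydroxybenzaldehyde adds across the terminal alkene with no by-product and no protecting group, giving the target directly. It exploits the ortho-hydroxy aryl ketone of the phloroglucinol ring (ring D), whose hydroxyl on the carbon next to the acylated carbon chelates rhodium. The cis-2,4-diarylchroman (rings A and C, C2 and C4) is set earlier by a catalytic asymmetric ortho-quinone methide–styrene [4+2] cycloaddition.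

Key step: step 6

Remarks on the chemistry:
- Ring labels: A is the benzo ring of the chroman, B the 4-hydroxyphenyl ring on C2, C the pyran ring, D the phloroglucinol ring on C4. The target is the (2R,4R) isomer, in which the two aryl groups on ring C are cis.
- The sense of asymmetric induction in step 3 is assigned by analogy. The (R) acid is written; its (S) antipode would be used if the sense proved opposite.
- Compounds 1, 3, 7 and 13 are taken as commercial. Catalyst-bound species of catalytic cycles and salt forms before work-up are described in the Why lines and not numbered.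

Step 1
Reactants: 1 1,3,5-tris(benzyloxy)benzene
Product: 2 2-bromo-1,3,5-tris(benzyloxy)benzene
Conditions: NBS (1.0 equiv), CH2Cl2, −78 °C to 0 °C
Reagents that add atoms: N-bromosuccinimide, O=C1CCC(=O)N1Br
Why: Electrophilic aromatic bromination of a trialkoxybenzene whose three free positions are equivalent, so one equivalent of NBS at low temperature should give the single monobromide.

Step 2
Reactants: 2 2-bromo-1,3,5-tris(benzyloxy)benzene; 3 4-(benzyloxy)-2-hydroxybenzaldehyde
Product: 6 racemic [4-(benzyloxy)-2-hydroxyphenyl][2,4,6-tris(benzyloxy)phenyl]methanol, via lithium phenoxide 4 (not isolated), via aryllithium 5 (not isolated)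
Conditions: 3, LiN(SiMe3)2 (1.0 equiv), THF, −78 °C; separately 2, n-BuLi (1.05 equiv), THF, −78 °C; combine, −78 to −40 °C; aq. NH4Cl, cold; chromatography on Et3N-deactivated silica
Reagents that add atoms: none
Why: Bromine–lithium exchange followed by 1,2-addition of the aryllithium to the aldehyde, whose phenol is masked beforehand as its lithium salt by a non-nucleophilic base; the carbinol centre is racemic and is erased in step 3.

Step 3
Reactants: 6 racemic [4-(benzyloxy)-2-hydroxyphenyl][2,4,6-tris(benzyloxy)phenyl]methanol; 7 4-(benzyloxy)styrene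
Product: 9 (2R,4R)-7-(benzyloxy)-2-[4-(benzyloxy)phenyl]-4-[2,4,6-tris(benzyloxy)phenyl]chromane, via ortho-quinone methide 8 (not isolated)
Conditions: (R)-N-triflylphosphoramide of 3,3'-bis(2,4,6-triisopropylphenyl)-1,1'-bi-2-naphthol (5 mol%), 7 (2 equiv), 4 Å MS, CH2Cl2, −20 °C to rt
Reagents that add atoms: none
Why: Chiral Brønsted acid-catalysed dehydration to the ortho-quinone methide and inverse-electron-demand oxa-[4+2] cycloaddition with the electron-rich styrene (a known asymmetric reaction type for ortho-hydroxybenzhydrols and styrenes), in which the endo transition state should set the 2,4-cis relationship and the phosphoramide anion bound to the quinone methide oxygen should shield one face to set C4 and C2 as (4R,2R).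

Step 4
Reactants: 9 (2R,4R)-7-(benzyloxy)-2-[4-(benzyloxy)phenyl]-4-[2,4,6-tris(benzyloxy)phenyl]chromane
Product: 10 2-[(2R,4R)-7-hydroxy-2-(4-hydroxyphenyl)chroman-4-yl]benzene-1,3,5-triol
Conditions: H2 (1 atm), Pd(OH)2/C, THF–MeOH, rt, stopped at full conversion
Reagents that add atoms: none
Why: Hydrogenolysis of the five aryl benzyl ethers under neutral conditions, which should leave the C2–O1 ether bond and both stereocentres untouched when the reaction is stopped on consumption of the ethers.

Step 5
Reactants: 10 2-[(2R,4R)-7-hydroxy-2-(4-hydroxyphenyl)chroman-4-yl]benzene-1,3,5-triol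
Product: 12 2,4,6-trihydroxy-3-[(2R,4R)-7-hydroxy-2-(4-hydroxyphenyl)chroman-4-yl]benzaldehyde, via iminium chloride 11 (not isolated)
Conditions: (chloromethylene)dimethyliminium chloride (1.1 equiv), MeCN, −20 °C to 0 °C; then H2O, 40 °C
Reagents that add atoms: (chloromethylene)dimethyliminium chloride, C[N+](C)=CCl.[Cl-]; water, O
Why: Vilsmeier–Haack formylation, which should occur on ring D because each of its two equivalent free positions is activated by three hydroxyl groups (rings A and B are far less nucleophilic) and should stop after one formylation because the iminium group deactivates the ring.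

Step 6
Reactants: 12 2,4,6-trihydroxy-3-[(2R,4R)-7-hydroxy-2-(4-hydroxyphenyl)chroman-4-yl]benzaldehyde; 13 1-undecene
Product: 14 1-{2,4,6-trihydroxy-3-[(2R,4R)-7-hydroxy-2-(4-hydroxyphenyl)chroman-4-yl]phenyl}dodecan-1-one (target)
Conditions: [RhCl(C8H12)]2 (C8H12 = 1,5-cyclooctadiene, 2.5 mol%), bulky biaryl phosphoramidite ligand (e.g. the BINOL-derived N,N-diisopropylphosphoramidite, 10 mol%), K3PO4 (10 mol%), 13 (3 equiv), degassed THF, 70 °C
Reagents that add atoms: none
Why: K3PO4 places monovalent rhodium on an ortho phenoxide oxygen of ring D, and chelation-assisted oxidative addition of the formyl C–H bond gives a five-membered acyl rhodium hydride chelate (trivalent rhodium); 1-undecene then inserts into the Rh–H bond in the anti-Markovnikov sense and C–C reductive elimination from the acyl(primary alkyl)rhodium species forms the carbonyl–CH2 bond. The closest known reaction type is the rhodium/phosphoramidite-catalysed intermolecular hydroacylation of unactivated terminal alkenes with salicylaldehydes. No ring is closed in the product (the rhodacycle is transient) and no stereocentre is created; C2 and C4 are spectators under these nearly neutral conditions. The step needs linear over branched selectivity, which the bulky phosphoramidite should provide by disfavouring the secondary alkyl rhodium species. It also needs hydroacylation to outrun decarbonylation, which the chelating ortho hydroxyl secures; either of the two ortho hydroxyls can serve and both lead to the same product. The remaining phenols should be tolerated because only a catalytic amount of a mild base is present.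

Compound list
1 | 1,3,5-tris(benzyloxy)benzene | c1ccc(COc2cc(OCc3ccccc3)cc(OCc3ccccc3)c2)cc1 | starting material
2 | 2-bromo-1,3,5-tris(benzyloxy)benzene | Brc1c(OCc2ccccc2)cc(OCc2ccccc2)cc1OCc1ccccc1 | intermediate
3 | 4-(benzyloxy)-2-hydroxybenzaldehyde | O=Cc1ccc(OCc2ccccc2)cc1O | starting material
4 | lithium 5-(benzyloxy)-2-formylphenoxide | [Li]Oc1cc(OCc2ccccc2)ccc1C=O | intermediate
5 | 2,4,6-tris(benzyloxy)phenyllithium | [Li]c1c(OCc2ccccc2)cc(OCc2ccccc2)cc1OCc1ccccc1 | intermediate
6 | racemic [4-(benzyloxy)-2-hydroxyphenyl][2,4,6-tris(benzyloxy)phenyl]methanol | OC(c1ccc(OCc2ccccc2)cc1O)c1c(OCc2ccccc2)cc(OCc2ccccc2)cc1OCc1ccccc1 | intermediate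
7 | 4-(benzyloxy)styrene | C=Cc1ccc(OCc2ccccc2)cc1 | starting material
8 | 3-(benzyloxy)-6-[2,4,6-tris(benzyloxy)benzylidene]cyclohexa-2,4-dien-1-one (ortho-quinone methide) | O=C1C=C(OCc2ccccc2)C=CC1=Cc1c(OCc2ccccc2)cc(OCc2ccccc2)cc1OCc1ccccc1 | intermediate
9 | (2R,4R)-7-(benzyloxy)-2-[4-(benzyloxy)phenyl]-4-[2,4,6-tris(benzyloxy)phenyl]chromane | C(c1ccccc1)Oc1cc(OCc2ccccc2)c([C@@H]2C[C@H](c3ccc(OCc4ccccc4)cc3)Oc3cc(OCc4ccccc4)ccc32)c(OCc2ccccc2)c1 | intermediate
10 | 2-[(2R,4R)-7-hydroxy-2-(4-hydroxyphenyl)chroman-4-yl]benzene-1,3,5-triol | Oc1cc(O)c([C@@H]2C[C@H](c3ccc(O)cc3)Oc3cc(O)ccc32)c(O)c1 | intermediate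
11 | N-{2,4,6-trihydroxy-3-[(2R,4R)-7-hydroxy-2-(4-hydroxyphenyl)chroman-4-yl]benzylidene}-N-methylmethanaminium chloride | C[N+](C)=Cc1c(O)cc(O)c([C@@H]2C[C@H](c3ccc(O)cc3)Oc3cc(O)ccc32)c1O.[Cl-] | intermediate
12 | 2,4,6-trihydroxy-3-[(2R,4R)-7-hydroxy-2-(4-hydroxyphenyl)chroman-4-yl]benzaldehyde | O=Cc1c(O)cc(O)c([C@@H]2C[C@H](c3ccc(O)cc3)Oc3cc(O)ccc32)c1O | intermediate
13 | 1-undecene | C=CCCCCCCCCC | starting material
14 | 1-{2,4,6-trihydroxy-3-[(2R,4R)-7-hydroxy-2-(4-hydroxyphenyl)chroman-4-yl]phenyl}dodecan-1-one | CCCCCCCCCCCC(=O)c1c(O)cc(O)c([C@@H]2C[C@H](c3ccc(O)cc3)Oc3cc(O)ccc32)c1O | target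

Total step count: 6
Longest linear sequence: 6 steps (1 → 2 → 6 → 9 → 10 → 12 → 14)

Steps most likely to fail

Step 3. The doubly ortho-substituted, strongly stabilised benzhydryl cation may react stepwise outside the chiral ion pair, eroding facial and endo control; self-condensation of 6 or cationic oligomerisation of 7 may also compete. The fallback sets out from 2 and comes back at 10, fixing C2 first by asymmetric conjugate addition and C4 by substrate-controlled hydrogenation. Benzylation of commercial 7-hydroxy-4H-chromen-4-one (BnBr, K2CO3, DMF) should give 7-(benzyloxy)-4H-chromen-4-one F1. Conjugate addition of 4-(benzyloxy)phenylboronic acid with Pd(OCOCF3)2 and the enantiomer of the tert-butyl pyridine-oxazoline ligand that delivers the (2R) product (NH4PF6, H2O, 1,2-dichloroethane, 60 °C) should give (2R)-7-(benzyloxy)-2-[4-(benzyloxy)phenyl]chroman-4-one F2. Aryllithium 5, made from 2 as in step 2 and transmetallated with anhydrous CeCl3 (THF, −78 °C) to suppress enolisation and the ring opening that would racemise C2, should add to F2 to give (2R)-7-(benzyloxy)-2-[4-(benzyloxy)phenyl]-4-[2,4,6-tris(benzyloxy)phenyl]chroman-4-ol F3 (either C4 epimer). Mild dehydration (pyridinium p-toluenesulfonate, toluene, 60 °C) should give (2R)-7-(benzyloxy)-2-[4-(benzyloxy)phenyl]-4-[2,4,6-tris(benzyloxy)phenyl]-2H-chromene F4. Hydrogenation (H2, Pd/C, EtOAc–MeOH) should deliver hydrogen to C3=C4 from the face opposite the C2 aryl group, giving the 2,4-cis product, and cleave the five benzyl ethers in the same operation to reach 10.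

Step 6. The acyl rhodium hydride may decarbonylate, the polyphenoxide may sequester the catalyst, the alkene may isomerise to internal undecenes, or insertion may turn branched. The fallback sets out from 9 (with 13) and comes back at 14; it forms the same carbonyl–CH2 bond on the protected series by a three-component carbonylative coupling. Iodination of ring D with N-iodosuccinimide (MeCN–CH2Cl2, 0 °C) should give (2R,4R)-7-(benzyloxy)-2-[4-(benzyloxy)phenyl]-4-[2,4,6-tris(benzyloxy)-3-iodophenyl]chromane F5. Hydroboration of 13 with 9-BBN-H (THF, rt) should give B-undecyl-9-borabicyclo[3.3.1]nonane F6. Carbonylative Suzuki–Miyaura coupling of F5 and F6 under CO (1 atm) with PdCl2(PPh3)2 and K3PO4 (THF, 50 °C) should give 1-{2,4,6-tris(benzyloxy)-3-[(2R,4R)-7-(benzyloxy)-2-[4-(benzyloxy)phenyl]chroman-4-yl]phenyl}dodecan-1-one F7. Hydrogenolysis (H2, Pd(OH)2/C, THF–MeOH, rt) should then give 14.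

Step 5. Formylation may stray to ring A or occur twice on ring D, phenols may be O-formylated, and the acid released may ionise the C4–ring D bond and epimerise C4. The fallback sets out from 9 and comes back at 12, formylating at the protected stage and then removing the benzyl groups without reduction. Vilsmeier–Haack formylation of 9 (POCl3, DMF, 0 to 60 °C; aq. NaOAc) should give 2,4,6-tris(benzyloxy)-3-[(2R,4R)-7-(benzyloxy)-2-[4-(benzyloxy)phenyl]chroman-4-yl]benzaldehyde F8, the trialkoxy ring being the most electron-rich and O-formylation being impossible. Debenzylation with BCl3 and pentamethylbenzene (CH2Cl2, −78 °C) should give 12 with the aldehyde intact.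

Further compounds
F1 | step 3 | 7-(benzyloxy)-4H-chromen-4-one | O=c1ccoc2cc(OCc3ccccc3)ccc12
F2 | step 3 | (2R)-7-(benzyloxy)-2-[4-(benzyloxy)phenyl]chroman-4-one | O=C1C[C@H](c2ccc(OCc3ccccc3)cc2)Oc2cc(OCc3ccccc3)ccc12
F3 | step 3 | (2R)-7-(benzyloxy)-2-[4-(benzyloxy)phenyl]-4-[2,4,6-tris(benzyloxy)phenyl]chroman-4-ol | OC1(c2c(OCc3ccccc3)cc(OCc3ccccc3)cc2OCc2ccccc2)C[C@H](c2ccc(OCc3ccccc3)cc2)Oc2cc(OCc3ccccc3)ccc21
F4 | step 3 | (2R)-7-(benzyloxy)-2-[4-(benzyloxy)phenyl]-4-[2,4,6-tris(benzyloxy)phenyl]-2H-chromene | C1(c2c(OCc3ccccc3)cc(OCc3ccccc3)cc2OCc2ccccc2)=C[C@H](c2ccc(OCc3ccccc3)cc2)Oc2cc(OCc3ccccc3)ccc21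
F5 | step 6 | (2R,4R)-7-(benzyloxy)-2-[4-(benzyloxy)phenyl]-4-[2,4,6-tris(benzyloxy)-3-iodophenyl]chromane | Ic1c(OCc2ccccc2)cc(OCc2ccccc2)c([C@@H]2C[C@H](c3ccc(OCc4ccccc4)cc3)Oc3cc(OCc4ccccc4)ccc32)c1OCc1ccccc1
F6 | step 6 | B-undecyl-9-borabicyclo[3.3.1]nonane | CCCCCCCCCCCB1C2CCCC1CCC2
F7 | step 6 | 1-{2,4,6-tris(benzyloxy)-3-[(2R,4R)-7-(benzyloxy)-2-[4-(benzyloxy)phenyl]chroman-4-yl]phenyl}dodecan-1-one | CCCCCCCCCCCC(=O)c1c(OCc2ccccc2)cc(OCc2ccccc2)c([C@@H]2C[C@H](c3ccc(OCc4ccccc4)cc3)Oc3cc(OCc4ccccc4)ccc32)c1OCc1ccccc1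
F8 | step 5 | 2,4,6-tris(benzyloxy)-3-[(2R,4R)-7-(benzyloxy)-2-[4-(benzyloxy)phenyl]chroman-4-yl]benzaldehyde | O=Cc1c(OCc2ccccc2)cc(OCc2ccccc2)c([C@@H]2C[C@H](c3ccc(OCc4ccccc4)cc3)Oc3cc(OCc4ccccc4)ccc32)c1OCc1ccccc1
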